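**Retrosynthetic overview**
1. The ring–ring bond and both quinone rings are made in one operation. Two molecules of the symmetrical resorcinol 2-methyl-5-[2-(2-methoxyphenyl)ethyl]benzene-1,3-diol react under KOH/O2. Of its two equivalent ring C–H carbons, one is oxygenated (aromaticity lost) and the other forms the C–C bond.
2. The CH2–CH2 link comes from an oxidative boron-Heck reaction of 5-borylated 2-methylresorcinol with 2-vinylanisole, hydrogenated in the same flask.
3. The boronate comes from sterically controlled iridium C–H borylation of 2-methylresorcinol at C5, with the phenols masked in situ as O-Bpin ethers.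
4. Ring order: no ring is built, since all four six-membered rings are bought as benzene rings. The two resorcinol rings become the quinone rings last, the first before the C–C coupling and the second after it.

Assumption: the SMILES carries no stereodescriptor (no stereocentre, and the biquinone axis is not specified), so the compound is made as drawn and no stereocontrol is needed.

**Step 1**
Reactants: 1 2-methylresorcinol (2-methylbenzene-1,3-diol)
Product: 4 2-methyl-5-(4,4,5,5-tetramethyl-1,3,2-dioxaborolan-2-yl)benzene-1,3-diol, via bis-boryl ether 2 (not isolated), via triboryl arene 3 (not isolated)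
Conditions: HBpin (4.5 equiv), THF, rt, 1 h; [Ir(OMe)(cod)]2 (1.5 mol %), dtbpy (3 mol %), 80 °C, 16 h; MeOH, rt
Reagents that add atoms: pinacolborane (HBpin), [H]B1OC(C)(C)C(C)(C)O1
Why: This is an Ishiyama–Miyaura–Hartwig iridium-catalysed C–H borylation in which HBpin first masks both phenols as O-Bpin ethers (2), the iridium trisboryl catalyst then attacks C5, the only C–H bond with no ortho substituent, to give 3 (a second borylation is sterically blocked), and methanol strips the O-Bpin groups; no stereocentre is formed.

**Step 2**
Reactants: 4 2-methyl-5-(4,4,5,5-tetramethyl-1,3,2-dioxaborolan-2-yl)benzene-1,3-diol; 5 2-vinylanisole (1-ethenyl-2-methoxybenzene)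
Product: 7 2-methyl-5-[2-(2-methoxyphenyl)ethyl]benzene-1,3-diol, via stilbene 6 (not isolated)
Conditions: Pd(OAc)2 (5 mol %), 2,9-dimethyl-1,10-phenanthroline (6 mol %), O2 (1 atm), DMF, 50 °C, 12 h; N2 purge, then 10% Pd/C, H2 (1 atm), DMF–MeOH, rt
Reagents that add atoms: none
Why: In the oxidative boron-Heck reaction 4 transmetalates to divalent palladium, the styrene inserts with the aryl group going to the unsubstituted terminus, β-hydride elimination gives the E-stilbene and O2 reoxidises zerovalent palladium, after which heterogeneous catalytic hydrogenation saturates the only C=C bond in the same flask; free phenols and the anisole are inert to both stages, the alkene geometry is erased, and no stereocentre results.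

**Step 3**
Reactants: 7 2-methyl-5-[2-(2-methoxyphenyl)ethyl]benzene-1,3-diol (two molecules)
Product: 10 4,4'-dihydroxy-2,2'-bis[2-(2-methoxyphenyl)ethyl]-5,5'-dimethyl-[1,1'-bi(cyclohexa-1,4-diene)]-3,3',6,6'-tetrone, via hydroxyquinone 8 (not isolated), via arylquinone 9 (not isolated)
Conditions: KOH (6 equiv), EtOH (0.5 M in 7), air, 0 °C, 2 h, then O2 (1 atm), rt, 12 h; 1 M HCl
Reagents that add atoms: dioxygen, O=O
Why: Proposed new method: the resorcinolate of 7 has two equivalent nucleophilic ring carbons (C4 and C6), and autoxidation oxygenates one of them para to a phenoxide, which destroys the aromaticity and the symmetry and gives the vinylogous acid 8. The only free ring carbon of 8 is the β-carbon of the enone that the hydroxyl group does not deactivate, so still unoxidised 7 (kept in excess by the slow air stage and the high concentration) adds there through its activated carbon in a Michael addition. O2 reoxidises the adduct to 9 and then oxygenates the last free position para to a phenoxide (radical pairing at the same carbons would give the same connectivity). The sequence ends at 10 because every ring carbon is then substituted, the phenethyl groups block closure to a dibenzofuran, and the product rests as a stabilised bis-enolate until acidification; no stereocentre is formed. The closest known reaction types are the Beam-type aerobic oxidation of 2,5-dialkylresorcinols to 2-hydroxy-1,4-benzoquinones in ethanolic KOH, where C–C-linked quinone dimers are recognised by-products, and the air dimerisation of benzene-1,2,4-triol at C5.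

**Compound list**
1 | 2-methylresorcinol (2-methylbenzene-1,3-diol) | Cc1c(O)cccc1O | starting material
2 | 2-methyl-1,3-bis[(4,4,5,5-tetramethyl-1,3,2-dioxaborolan-2-yl)oxy]benzene | Cc1c(OB2OC(C)(C)C(C)(C)O2)cccc1OB1OC(C)(C)C(C)(C)O1 | intermediate
3 | 2-methyl-5-(4,4,5,5-tetramethyl-1,3,2-dioxaborolan-2-yl)-1,3-bis[(4,4,5,5-tetramethyl-1,3,2-dioxaborolan-2-yl)oxy]benzene | Cc1c(OB2OC(C)(C)C(C)(C)O2)cc(B2OC(C)(C)C(C)(C)O2)cc1OB1OC(C)(C)C(C)(C)O1 | intermediate
4 | 2-methyl-5-(4,4,5,5-tetramethyl-1,3,2-dioxaborolan-2-yl)benzene-1,3-diol | Cc1c(O)cc(B2OC(C)(C)C(C)(C)O2)cc1O | intermediate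
5 | 2-vinylanisole (1-ethenyl-2-methoxybenzene) | COc1ccccc1C=C | starting material
6 | 5-[(E)-2-(2-methoxyphenyl)ethenyl]-2-methylbenzene-1,3-diol | COc1ccccc1/C=C/c1cc(O)c(C)c(O)c1 | intermediate
7 | 2-methyl-5-[2-(2-methoxyphenyl)ethyl]benzene-1,3-diol | COc1ccccc1CCc1cc(O)c(C)c(O)c1 | intermediate
8 | 2-hydroxy-6-[2-(2-methoxyphenyl)ethyl]-3-methylcyclohexa-2,5-diene-1,4-dione | COc1ccccc1CCC1=CC(=O)C(C)=C(O)C1=O | intermediate
9 | 5-{2,4-dihydroxy-6-[2-(2-methoxyphenyl)ethyl]-3-methylphenyl}-2-hydroxy-6-[2-(2-methoxyphenyl)ethyl]-3-methylcyclohexa-2,5-diene-1,4-dione | COc1ccccc1CCC1=C(c2c(O)c(C)c(O)cc2CCc2ccccc2OC)C(=O)C(C)=C(O)C1=O | intermediate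
10 | 4,4'-dihydroxy-2,2'-bis[2-(2-methoxyphenyl)ethyl]-5,5'-dimethyl-[1,1'-bi(cyclohexa-1,4-diene)]-3,3',6,6'-tetrone (CNP0293637.0) | COc1ccccc1CCC1=C(C2=C(CCc3ccccc3OC)C(=O)C(O)=C(C)C2=O)C(=O)C(C)=C(O)C1=O | target

**Total step count:** 3. **Longest linear sequence:** 3.

**Steps most likely to fail**

Step 3 (highest risk). The autoxidation may stop at 8, may add solvent or hydroxide at the free quinone carbon, or may degrade the product on long exposure to base. The fallback sets out from 7 and comes back at 10, and it replaces the one-flask autoxidation with a directed cross-coupling of a separately made electrophile and nucleophile.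
- Half of 7 is oxidised with stabilised 2-iodoxybenzoic acid in EtOAc, and hydroxyquinone 8 is isolated.
- Compound 8 is combined with one equivalent of untouched 7 in CH2Cl2/CF3CO2H. Under acid, 8 is neutral and a better acceptor, and Friedel–Crafts-type conjugate addition gives 6,6'-bis[2-(2-methoxyphenyl)ethyl]-3,3'-dimethylbiphenyl-2,2',4,4',5-pentaol F1.
- F1 is oxidised on both rings with (KSO3)2NO in aqueous acetone/KH2PO4 (Teuber oxidation) to give 10.

Step 2. The pinacol ester may transmetalate slowly. Under O2 it may also give homocoupled biaryl, phenol from the boronate, or the branched 1,1-diarylethene. The fallback sets out from 4 and comes back at 7, and it replaces alkene C–H arylation under O2 with a cross-coupling to a vinyl electrophile under N2.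
- Commercial (E)-2-methoxycinnamic acid is treated with NBS and catalytic LiOAc in MeCN–H2O (catalytic Hunsdiecker reaction) to give (E)-1-(2-bromoethenyl)-2-methoxybenzene F2.
- Suzuki–Miyaura coupling of F2 with 4 (Pd(PPh3)4, K2CO3, dioxane–H2O, 80 °C) gives stilbene 6, which is now isolated.
- Hydrogenation of 6 over 10% Pd/C gives 7.

Step 1. The O-Bpin groups may steer some borylation to the ortho carbons, or residual phenol may inhibit the catalyst. The fallback sets out from 1 and comes back at 4, and it replaces transient masking with isolated bulky protecting groups, so that steric effects alone decide the site.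
- Compound 1 is silylated with TBSCl/imidazole in DMF to give 1,3-bis(tert-butyldimethylsilyloxy)-2-methylbenzene F3.
- F3 is borylated with B2pin2, [Ir(OMe)(cod)]2 and dtbpy in hexane at 60 °C to give 1,3-bis(tert-butyldimethylsilyloxy)-2-methyl-5-(4,4,5,5-tetramethyl-1,3,2-dioxaborolan-2-yl)benzene F4.
- F4 is desilylated with Bu4NF/AcOH in THF to give 4.

**Further compounds**
F1 | step 3 | 6,6'-bis[2-(2-methoxyphenyl)ethyl]-3,3'-dimethylbiphenyl-2,2',4,4',5-pentaol | COc1ccccc1CCc1c(O)c(O)c(C)c(O)c1-c1c(O)c(C)c(O)cc1CCc1ccccc1OC
F2 | step 2 | (E)-1-(2-bromoethenyl)-2-methoxybenzene | COc1ccccc1/C=C/Br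
F3 | step 1 | 1,3-bis(tert-butyldimethylsilyloxy)-2-methylbenzene | Cc1c(O[Si](C)(C)C(C)(C)C)cccc1O[Si](C)(C)C(C)(C)C
F4 | step 1 | 1,3-bis(tert-butyldimethylsilyloxy)-2-methyl-5-(4,4,5,5-tetramethyl-1,3,2-dioxaborolan-2-yl)benzene | Cc1c(O[Si](C)(C)C(C)(C)C)cc(B2OC(C)(C)C(C)(C)O2)cc1O[Si](C)(C)C(C)(C)C
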